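**Retrosynthetic overview**
1. Rings A and B are bought as acetophenone 1 and aldehyde 2; a Claisen–Schmidt C–C disconnection leads back to them from chalcone 3, whose ring A is symmetric.
2. Ring C, the only ring formed, is closed from 3 by an enantioselective chalcone-isomerase-type oxa-Michael addition (flavanone 4), then hydroxylated at C3 in the manner of flavanone 3-hydroxylase (via 5 and 6), in one flask, to dihydroflavonol 7.
3. The C6–benzylic bond is made last: 7 plus p-quinone methide 9 (from alcohol 8) give target 10 by a catalyst-controlled Friedel–Crafts alkylation.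
4. Stereocentres: C2 in step 2 (catalyst), C3 in step 2 (relayed from C2), benzylic carbon in step 3 (catalyst).

Assumption: the presumed biosynthesis is chalcone → (2S)-flavanone → (2R,3R)-dihydroflavonol → C6 alkylation by the p-quinone methide of 4-vinylphenol.
Assumption: the sense of induction of the chiral catalysts in steps 2 and 3 is not known in advance; it is established in a first analytical run.

Target descriptors read from the SMILES: 2R, 3R (2,3-trans), benzylic 1R; the substituent sits at C6, between 5-OH and 7-OMe.

**Step 1**
Reactants: 1 2',6'-dihydroxy-4'-methoxyacetophenone; 2 4-hydroxybenzaldehyde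
Product: 3 (E)-2',6',4-trihydroxy-4'-methoxychalcone
Conditions: KOH (60% aq, 15 equiv), EtOH, Ar, 0 °C → rt, 48 h; then poured into ice-cold 2 M HCl (pH 3), solid filtered cold
Reagents that add atoms: none
Why: Claisen–Schmidt aldol condensation with E1cB dehydration gives the E-enone, which rests in strong base as the ring-open polyphenoxide, so fast cold acidification releases the chalcone before it can close to racemic flavanone.

**Step 2**
Reactants: 3 (E)-2',6',4-trihydroxy-4'-methoxychalcone
Product: 7 (2R,3R)-7-O-methylaromadendrin, via (2S)-sakuranetin 4 (not isolated), via tris-TMS enol ether 5 (not isolated), via tris-TMS silyloxy epoxide 6 (not isolated)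
Conditions: a) 9-amino-9-deoxy-epi-quinidine or -epi-quinine N'-[3,5-bis(trifluoromethyl)phenyl]thiourea (10 mol%, pseudoenantiomer giving (2S)-4), CH2Cl2/Et2O 5:1, −20 °C, 48 h; b) TMSOTf (3.5 equiv), Et3N (3.8 equiv), 0 °C, 1 h; c) DMDO (2.0 equiv, acetone), −40 → 0 °C; d) 1 M HCl, MeOH, 0 °C → rt
Reagents that add atoms: dimethyldioxirane (DMDO), CC1(C)OO1
Why: Proposed new method: a one-flask mimic of chalcone isomerase followed by flavanone 3-hydroxylase, in which the quinuclidine nitrogen activates one of the two equivalent ortho OH groups while the thiourea and the other, chelating OH hold the s-cis enone, so the 6-endo oxa-Michael addition closes ring C on one enone face and sets C2 (S, no regiochemical issue because ring A is symmetric); soft enolisation with TMSOTf/Et3N then avoids the E1cB ring opening that would racemise C2, DMDO epoxidises the enol ether on the face opposite the 2-aryl group, and acid methanolysis opens the silyloxy epoxide and removes all TMS groups to give the 2,3-trans (2R,3R) ketol; the closest known reactions are the cinchona–thiourea oxa-Michael cyclisation of activated 2'-hydroxychalcones and the trans-selective Rubottom oxidation of flavanone silyl enol ethers.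

**Step 3**
Reactants: 7 (2R,3R)-7-O-methylaromadendrin; 8 racemic 1-(4-hydroxyphenyl)ethanol
Product: 10 (2R,3R)-6-[(1R)-1-(4-hydroxyphenyl)ethyl]-7-O-methylaromadendrin (CNP0217438.1), via p-quinone methide 9 (not isolated)
Conditions: 3,3'-bis(2,4,6-triisopropylphenyl)-1,1'-binaphthyl-2,2'-diyl hydrogen phosphate (TRIP, 10 mol%, using the enantiomer that gives the (R) benzylic centre), 5 Å MS, CH2Cl2/MeCN 4:1, 0 °C → rt, 8 (1.2 equiv) added over 6 h
Reagents that add atoms: none
Why: Proposed new method: the chiral phosphoric acid dehydrates 8 to p-quinone methide 9 and holds it by a P–OH···O=C hydrogen bond while its P=O accepts the 5-OH of 7, so ring A attacks the exocyclic carbon of 9 (1,6-addition, Friedel–Crafts alkylation) from C6, the position ortho to the only free ring-A hydroxyl and the site that electrophilic iodination of 5-hydroxy-7-methoxyflavonoids also selects, and the catalyst pocket rather than the remote C2/C3 centres sets the (R) benzylic centre; the closest known reaction type is the chiral-phosphoric-acid-catalysed enantioselective 1,6-addition of phenols, naphthols and indoles to p-quinone methides generated in situ from p-hydroxybenzyl alcohols.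

**Compound list**
1 | 2',6'-dihydroxy-4'-methoxyacetophenone, 1-(2,6-dihydroxy-4-methoxyphenyl)ethan-1-one | CC(=O)c1c(O)cc(OC)cc1O | starting material
2 | 4-hydroxybenzaldehyde | O=Cc1ccc(O)cc1 | starting material
3 | (E)-1-(2,6-dihydroxy-4-methoxyphenyl)-3-(4-hydroxyphenyl)prop-2-en-1-one | COc1cc(O)c(C(=O)/C=C/c2ccc(O)cc2)c(O)c1 | intermediate
4 | (2S)-sakuranetin, (2S)-5-hydroxy-2-(4-hydroxyphenyl)-7-methoxychroman-4-one | COc1cc2c(c(O)c1)C(=O)C[C@@H](c1ccc(O)cc1)O2 | intermediate
5 | (2S)-7-methoxy-4,5-bis(trimethylsilyloxy)-2-[4-(trimethylsilyloxy)phenyl]-2H-chromene | COc1cc2c(c(O[Si](C)(C)C)c1)C(O[Si](C)(C)C)=C[C@@H](c1ccc(O[Si](C)(C)C)cc1)O2 | intermediate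
6 | 3,4-epoxide of 5 (3,4-epoxy-7-methoxy-4,5-bis(trimethylsilyloxy)-2-[4-(trimethylsilyloxy)phenyl]chroman), oxirane oxygen on the face opposite the 2-aryl group, C2 arranged as in 4 | COc1cc2c(c(O[Si](C)(C)C)c1)[C@]3(O[Si](C)(C)C)O[C@@H]3[C@@H](c1ccc(O[Si](C)(C)C)cc1)O2 | intermediate
7 | (2R,3R)-7-O-methylaromadendrin, (2R,3R)-3,5-dihydroxy-2-(4-hydroxyphenyl)-7-methoxychroman-4-one | COc1cc2c(c(O)c1)C(=O)[C@H](O)[C@@H](c1ccc(O)cc1)O2 | intermediate
8 | 1-(4-hydroxyphenyl)ethanol, racemic | CC(O)c1ccc(O)cc1 | starting material
9 | 4-ethylidenecyclohexa-2,5-dien-1-one (p-quinone methide) | CC=C1C=CC(=O)C=C1 | intermediate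
10 | (2R,3R)-3,5-dihydroxy-2-(4-hydroxyphenyl)-6-[(1R)-1-(4-hydroxyphenyl)ethyl]-7-methoxy-2,3-dihydro-4H-chromen-4-one | COc1cc2c(c(O)c1[C@H](C)c1ccc(O)cc1)C(=O)[C@H](O)[C@@H](c1ccc(O)cc1)O2 | target

**Totals**
Total step count: 3. Longest linear sequence: 3 (1 → 3 → 7 → 10).

**Steps most likely to fail, with fallbacks**

Step 3 (most risky). The risks are C8 instead of C6 attack, double alkylation, and weak catalyst control of the benzylic centre; a C8 isomer is separable by chromatography, but the benzylic epimer is not easily removed. The fallback fixes position and configuration by cross-coupling and sets out from 7. Compound 7 is iodinated at C6 (ortho to the chelated 5-OH) with benzyltrimethylammonium dichloroiodate and CaCO3 in CH2Cl2/MeOH to give 6-iodo-7-O-methylaromadendrin F3. F3 then undergoes an enantioselective nickel hydride hydroarylation of commercial 4-acetoxystyrene (NiI2, divalent nickel, with a chiral bis(imidazoline) ligand, (MeO)2MeSiH, KF, DMA, rt; Markovnikov Ni–H insertion, then aryl–benzyl bond formation) to give the 4''-O-acetate of the target F4. Acid methanolysis of F4 (catalytic HCl in MeOH, rt) returns to the route at 10.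

Step 2. The risks are insufficient enantioselectivity in closing an unactivated chalcone and loss of material in the one-flask silylation/oxidation; 7 is crystalline, so moderate ee can be upgraded by recrystallisation before step 3. The fallback sets C2 by asymmetric conjugate addition and sets out from 1. Compound 1 is formylated and cyclodehydrated (HCO2Et, NaH, THF; then HCl/AcOH) to 5-hydroxy-7-methoxychromone F2. F2 takes up 4-hydroxyphenylboronic acid under Pd(OCOCF3)2 (divalent palladium) with a chiral tert-butyl pyridine-oxazoline ligand (enantiomer chosen for 2S), NH4PF6 and water in 1,2-dichloroethane at 60 °C. This returns to the route at 4, which is then isolated, recrystallised and carried through parts b to d of step 2.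

Step 1. The risks are low conversion with three free phenols and partial closure to racemic flavanone on work-up, which would erode the ee of step 2. The fallback sets out from 1 and 2 and makes the C–C bond under acid instead: BF3·OEt2 in dioxane at rt (aldol condensation through the BF2 chelate of 1), then brief warming in AcOH, gives racemic sakuranetin F1. F1 is ring-opened by retro-oxa-Michael reaction in 50% aqueous KOH at 60 °C, and the orange polyphenoxide is quenched into ice-cold HCl to return to the route at 3.

**Further compounds**
F1 | step 1 | racemic sakuranetin, 5-hydroxy-2-(4-hydroxyphenyl)-7-methoxychroman-4-one | COc1cc2c(c(O)c1)C(=O)CC(c1ccc(O)cc1)O2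
F2 | step 2 | 5-hydroxy-7-methoxy-4H-chromen-4-one | COc1cc(O)c2c(c1)occc2=O
F3 | step 3 | (2R,3R)-3,5-dihydroxy-2-(4-hydroxyphenyl)-6-iodo-7-methoxychroman-4-one | COc1cc2c(c(O)c1I)C(=O)[C@H](O)[C@@H](c1ccc(O)cc1)O2
F4 | step 3 | 4-[(1R)-1-[(2R,3R)-3,5-dihydroxy-2-(4-hydroxyphenyl)-7-methoxy-4-oxochroman-6-yl]ethyl]phenyl acetate | COc1cc2c(c(O)c1[C@H](C)c1ccc(OC(C)=O)cc1)C(=O)[C@H](O)[C@@H](c1ccc(O)cc1)O2
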